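Amounts first. I want the electrophile left in the flask at 15 min.

| flask | electrophile | nucleophile | free base | protic impurity | remark | time |
|---|---|---|---|---|---|---|
| autumn | 0.20 M | 0.80 M | 0.40 M | 0.040 M | run made earlier |  |
| spring | 0.80 M | 0.80 M | 0.40 M | 0.040 M | run made earlier |  |
| summer | 0.40 M | 0.80 M | 0.60 M | 0.040 M | run made earlier |  |
| flask | 0.40 M | 0.800 M | 0.400 M | 0.0400 M |  | 15 min |

- autumn (time / min: electrophile / %, product / %): 2.50: 23.2, 38.5; 5.00: 10.4, 53.5; 8.00: 7.9, 61.8; 10.0: 5.9, 65.3; 12.0: 5.0, 69.9; 15.0: 5.4, 74.4
- spring (time / min: electrophile / %, product / %): 2.50: 25.5, 37.4; 5.00: 15.9, 44.6; 8.00: 14.3, 50.7; 10.0: 10.5, 54.9; 12.0: 11.2, 56.1; 15.0: 14.0, 58.0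
- summer (time / min: electrophile / %, product / %): 3.00: 21.3, 41.0; 6.00: 11.8, 52.9; 10.0: 7.5, 63.6; 12.0: 8.1, 64.0; 15.0: 6.5, 71.3

(each reading ± 1 percentage point)

- what has gone from electrophile into another species counts as reacted, even if it can come back
- a reading or a percentage of product counts all its forms, free or not
- the earlier runs do not show how much of nucleophile is bound; that part of a forecast is a guess

- part of the electrophile that has reacted at 15 min
- share of the unused nucleophile that is free and not bound as protonated nucleophile, at 15 min

1. Electrophile and product do not add up to the charge. In the summer run the missing share at 10.0 min is 28.9%, against a scatter of 1 percentage point on each reading.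

2. Between 10.0 min and 15.0 min the missing share and the electrophile both end lower, so I divide one by the other and time drops out. The ratio reads 3.85, then 3.42. Pooling the last three summer readings gives the hold-up ratio, missing share over [electrophile]: 3.57.

3. The weak link is that summer carried 0.60 M of free base, not 0.400 M. Autumn and spring carry the flask's base and bracket its electrophile, so I pool them the same way. They give 4.55 and 2.67. That is an exponent of −0.384 in the charge and a geometric mean of 3.48, close to summer's ratio.

4. Electrophile left is (charge − product)/(1 + ratio). With summer's 71.3% of product, my reckoning leaves 6.40%, so I commit to 93.6% reacted. An error in product reaches this estimate multiplied by 0.223.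

The forecast, reading late electrophile directly, says 92% (89.5% to 94.5%), a little below mine, and 92% free (75% to 99%), a guess I adopt. It expects “a reversible hidden intermediate or reservoir”.

The flask gives 93.2% reacted and 87.0% free.

    electrophile + nucleophile → acid set free + product (k = 0.00750 L mol⁻¹ s⁻¹)
    nucleophile + acid set free ⇌ protonated nucleophile, settled at all times (K = 2100 L mol⁻¹)
    acid set free + free base ⇌ salt of the base, settled at all times (K = 20000 L mol⁻¹)
    electrophile ⇌ dormant form (K = 2.40, k = 0.00640 s⁻¹)
    crystals ⇌ product, rate k5*(cs5 - [product]) while solid is left; crystals form when [product] > cs5 (solubility = 0.300 M, k = 0.100 s⁻¹)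
    protic impurity + free base → quenched reagent (k = 2.00 L mol⁻¹ s⁻¹)

At 15.0 min the flask holds 23.4% as dormant form, the resting state of the unused electrophile, against 6.85% as electrophile, a hold-up ratio of 3.42. For the neighbour with 0.68 M of electrophile, the exponent puts the ratio at 2.92, and its 62.0% of product then gives 9.69% electrophile left. That neighbour holds 9.55%.

(The readings are simulated for substances that don't exist; noise was put on by code.)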